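**Plan**

1. Target locants: C1 (CMe2), C2 (CBr=), C3, C4 (CHOH), C5 (C=CH2), C6 (spiro), C7, C8 (CHBr), C9 (CMeCl), C10, C11. Retrosynthesis: C4–OH ⇐ C4=O ⇐ allylic CH2; C2 vinyl bromide ⇐ C2 ketone (kept as a ketal); C9–Cl and C9–CH3 ⇐ C9 ketone, C8–Br ⇐ its α-bromination; ring B is then cut at C6–C7 and C8–C9.
2. Enabling feature: the methylidene carbon C5 of ring A is a masked ketone whose α-carbon is the spiro atom C6, and C9 lies 1,4 to C6 across ring B (via C11–C10) and is a masked ester carbon. A C6 enolate that already carries the C11–C10–C9 ester arm can therefore take up C7–C8 as methyl acrylate: Michael addition makes C6–C7, Dieckmann closure makes C8–C9. The CO2Me left on C8 is a helper, removed in step 8.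
3. Forward order: ring A first (phenol → quinone monoketal → cuprate addition sets the C1 gem-dimethyl group and the enolate position → methylidene ketone → ester arm); ring B by the spiroannulation; then C5 methylenation, ring B halogenation, C2 vinyl bromide, C4 oxidation and reduction.
4. Stereochemistry: ketone 15 is achiral. One enantiotopos-selective deprotonation with a chiral lithium amide fixes C6 and decides which α-carbon becomes C8; C8 by equilibration to the equatorial bromide; C9 by chloride opening of the bromonium ion anti to Br; C4 by CBS reduction under reagent control.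
5. Bromochlorination of a C8=C9 alkene is avoided: diaxial addition in the chair that keeps C1 equatorial would put Br cis to C5, the wrong series.

Key step: step 6

Assumption: the sense of induction of the chiral lithium amide (step 9) and of the CBS catalyst (step 15) follows the accepted models; if either proves opposite, the enantiomeric amine or catalyst is used. Intermediates are named with their own IUPAC locants.

**Route**

Step 1
Reactants: 1 4-methoxy-3-methylphenol
Product: 2 4,4-dimethoxy-3-methylcyclohexa-2,5-dien-1-one
Conditions: PhI(OAc)2, MeOH, 0 °C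
Reagents that add atoms: methanol CO
Why: Oxidative dearomatisation of a para-alkoxyphenol by a hypervalent iodine reagent in methanol gives the quinone monoketal, which carries the later C2 carbonyl in protected form; no stereocentre is formed.

Step 2
Reactants: 2 4,4-dimethoxy-3-methylcyclohexa-2,5-dien-1-one
Product: 3 4,4-dimethoxy-3-methylcyclohex-2-en-1-one
Conditions: H2 (1 atm), RhCl(PPh3)3 (5 mol %), benzene, 23 °C
Reagents that add atoms: none
Why: Homogeneous hydrogenation should reduce the unhindered disubstituted double bond much faster than the methyl-bearing trisubstituted one, and the neutral medium leaves the ketal intact (chemoselective alkene hydrogenation).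

Step 3
Reactants: 3 4,4-dimethoxy-3-methylcyclohex-2-en-1-one
Product: 5 2-[(dimethylamino)methyl]-4,4-dimethoxy-3,3-dimethylcyclohexan-1-one (racemic), via silyl enol ether 4 (not isolated)
Conditions: Me2CuLi, Me3SiCl, THF, −78 → −20 °C; then Me2N=CH2+ I−, CH2Cl2, 23 °C; aq NaHCO3
Reagents that add atoms: lithium dimethylcuprate C[Cu-]C.[Li+]; N,N-dimethylmethyleneiminium iodide C[N+](C)=C.[I-]
Why: Chlorosilane-accelerated conjugate addition of the cuprate makes the gem-dimethyl carbon and gives the enol silane only on the side of that carbon, which the iminium salt then aminomethylates (conjugate addition with enolate trapping, Mannich reaction); the new stereocentre is racemic and is destroyed in step 4.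

Step 4
Reactants: 5 2-[(dimethylamino)methyl]-4,4-dimethoxy-3,3-dimethylcyclohexan-1-one
Product: 7 4,4-dimethoxy-3,3-dimethyl-2-methylidenecyclohexan-1-one, via ammonium iodide 6 (not isolated)
Conditions: MeI, CH2Cl2, 23 °C; then NaHCO3, H2O/CH2Cl2, 23 °C
Reagents that add atoms: none
Why: Quaternisation and E1cB loss of trimethylamine (Mannich base methiodide elimination) give the α-methylidene ketone, its position fixed by where the aminomethyl group was placed.

Step 5
Reactants: 7 4,4-dimethoxy-3,3-dimethyl-2-methylidenecyclohexan-1-one; 8 1-methoxy-1-(trimethylsilyloxy)ethene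
Product: 9 methyl 3-[5,5-dimethoxy-6,6-dimethyl-2-(trimethylsilyloxy)cyclohex-1-en-1-yl]propanoate
Conditions: MeCN, 55 °C
Reagents that add atoms: none
Why: Mukaiyama–Michael addition of the ketene silyl acetal to the unhindered methylidene terminus, with silyl transfer, installs the three-carbon ester arm and gives the tetrasubstituted enol silane regiospecifically on the side of the quaternary carbon.

Step 6
Reactants: 9 methyl 3-[5,5-dimethoxy-6,6-dimethyl-2-(trimethylsilyloxy)cyclohex-1-en-1-yl]propanoate; 10 methyl acrylate
Product: 13 methyl 10,10-dimethoxy-11,11-dimethyl-3,7-dioxospiro[5.5]undecane-2-carboxylate (racemic), via potassium enolate 11 (not isolated), via Michael adduct enolate 12 (not isolated)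
Conditions: KOtBu (1.05 equiv), THF, −78 → −40 °C; methyl acrylate (1.0 equiv), −78 → 23 °C; AcOH
Reagents that add atoms: none
Why: Desilylation of 9 by KOtBu unveils the tetrasubstituted potassium enolate 11 at the carbon between the carbonyl and the CMe2 carbon; its conjugate addition to methyl acrylate forms the first bond and makes the quaternary spiro carbon, and the ester enolate 12 then closes ring B on the ester of the three-carbon arm, with deprotonation of the β-keto ester driving the sequence. The closest known reaction type is the Michael–Dieckmann annulation of carbonyl compounds with acrylates, here run as a spiroannulation on a preformed enolate. Ring B closes by 6-exo-trig acyl substitution (Dieckmann condensation). The spiro carbon is made quaternary without any stereochemical demand: its two three-carbon arms are constitutionally identical before closure, so either direction of condensation gives the same racemic β-keto ester 13, and the centre is no longer stereogenic in 15. The selectivity needed is regiochemical, reaction at the hindered α-carbon and not at the CH2 on the other side of the ketone, and it is secured by the enol silane, which fixes the enolate position, and by using one equivalent of acrylate; preference for ring closure over acrylate oligomerisation rests on the intramolecular six-ring closure.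

Step 7
Reactants: 13 methyl 10,10-dimethoxy-11,11-dimethyl-3,7-dioxospiro[5.5]undecane-2-carboxylate
Product: 14 methyl 10,10-dimethoxy-11,11-dimethyl-7-methylidene-3-oxospiro[5.5]undecane-2-carboxylate (racemic)
Conditions: Ph3P=CH2 (4 equiv, from Ph3PCH3Br and KOtBu), toluene, 23 → 80 °C
Reagents that add atoms: methyltriphenylphosphonium bromide C[P+](c1ccccc1)(c1ccccc1)c1ccccc1.[Br-]
Why: The first equivalent of ylide turns the β-keto ester into its unreactive enolate, so Wittig methylenation should occur only at the ring A ketone next to the quaternary carbon, a ketone type known to accept this ylide on heating.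

Step 8
Reactants: 14 methyl 10,10-dimethoxy-11,11-dimethyl-7-methylidene-3-oxospiro[5.5]undecane-2-carboxylate
Product: 15 10,10-dimethoxy-11,11-dimethyl-7-methylidenespiro[5.5]undecan-3-one (achiral)
Conditions: LiCl, H2O, DMSO, 150 °C
Reagents that add atoms: none
Why: Krapcho dealkoxycarbonylation removes the ester helper under neutral conditions that spare ketal and alkene, and leaves an achiral ketone whose two α-methylene groups are enantiotopic.

Step 9
Reactants: 15 10,10-dimethoxy-11,11-dimethyl-7-methylidenespiro[5.5]undecan-3-one
Product: 16 {[(6S)-10,10-dimethoxy-11,11-dimethyl-7-methylidenespiro[5.5]undec-2-en-3-yl]oxy}trimethylsilane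
Conditions: (R,R)-bis(1-phenylethyl)amine, n-BuLi, Me3SiCl (present during deprotonation), THF, −100 °C
Reagents that add atoms: chlorotrimethylsilane C[Si](C)(C)Cl
Why: Enantiotopos-selective deprotonation of a 4,4-disubstituted cyclohexanone by a chiral lithium amide with in situ silylation makes the spiro carbon stereogenic; the base distinguishes the two axial α-hydrogens of the chair in which the CMe2 carbon is equatorial, and the (6S) sense is assigned by analogy with 4-tert-butylcyclohexanone.

Step 10
Reactants: 16 {[(6S)-10,10-dimethoxy-11,11-dimethyl-7-methylidenespiro[5.5]undec-2-en-3-yl]oxy}trimethylsilane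
Product: 18 (2S,6S)-2-bromo-10,10-dimethoxy-11,11-dimethyl-7-methylidenespiro[5.5]undecan-3-one, via axial bromo ketone 17 (not isolated)
Conditions: NBS, THF, −78 °C; then LiBr, acetone, 23 °C
Reagents that add atoms: N-bromosuccinimide O=C1CCC(=O)N1Br
Why: Bromination of the enol silane puts bromine on the carbon chosen in step 9, and bromide exchange (SN2 epimerisation of the α-bromo ketone) should settle on the equatorial bromide trans to the axial methylidene-bearing carbon, which avoids the 1,3-diaxial contact of the other epimer.

Step 11
Reactants: 18 (2S,6S)-2-bromo-10,10-dimethoxy-11,11-dimethyl-7-methylidenespiro[5.5]undecan-3-one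
Product: 19 (2S,6S)-2-bromo-10,10-dimethoxy-3,11,11-trimethyl-7-methylidenespiro[5.5]undecan-3-ol (both C3 epimers)
Conditions: MeMgBr, THF, −78 °C; then H2O at −78 °C
Reagents that add atoms: methylmagnesium bromide C[Mg]Br
Why: Grignard 1,2-addition to the only ketone at low temperature brings in the methyl group of the future C(Me)Cl carbon; the configuration of the carbinol carbon is not relied on because both epimers converge in step 12.

Step 12
Reactants: 19 (2S,6S)-2-bromo-10,10-dimethoxy-3,11,11-trimethyl-7-methylidenespiro[5.5]undecan-3-ol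
Product: 21 (6S,8S,9S)-8-bromo-9-chloro-1,1,9-trimethyl-5-methylidenespiro[5.5]undecan-2-one, via chloro ketal 20 (not isolated)
Conditions: 1-chloro-N,N,2-trimethylprop-1-en-1-amine, CH2Cl2, 0 → 23 °C; then 1 M HCl, THF, 23 °C
Reagents that add atoms: 1-chloro-N,N,2-trimethylprop-1-en-1-amine CC(C)=C(Cl)N(C)C; water O
Why: The α-chloroenamine converts the tertiary alcohol into its chloride under neutral conditions that spare the exocyclic alkene (deoxychlorination through an alkoxyiminium ion pair); ionisation is assisted by the neighbouring bromine, chloride should open the bromonium ion at the tertiary carbon anti to bromine to give the trans bromochloride from either carbinol epimer, and dilute acid then hydrolyses the ketal.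

Step 13
Reactants: 21 (6S,8S,9S)-8-bromo-9-chloro-1,1,9-trimethyl-5-methylidenespiro[5.5]undecan-2-one
Product: 22 (6S,8S,9S)-2,8-dibromo-9-chloro-1,1,9-trimethyl-5-methylidenespiro[5.5]undec-2-ene
Conditions: (PhO)3P, Br2, Et3N, CH2Cl2, −78 → 40 °C
Reagents that add atoms: bromine BrBr
Why: Halogenative dehydration of a ketone by the triphenyl phosphite–bromine adduct gives the vinyl bromide; the ketone can enolise only away from the CMe2 carbon, so only one double-bond position is possible, and the preformed bromophosphonium salt should leave the alkene alone.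

Step 14
Reactants: 22 (6S,8S,9S)-2,8-dibromo-9-chloro-1,1,9-trimethyl-5-methylidenespiro[5.5]undec-2-ene
Product: 23 (6S,8S,9S)-2,8-dibromo-9-chloro-1,1,9-trimethyl-5-methylidenespiro[5.5]undec-2-en-4-one
Conditions: CrO3, 3,5-dimethylpyrazole, CH2Cl2, −20 °C
Reagents that add atoms: chromium trioxide O=[Cr](=O)=O
Why: Allylic oxidation by the CrO3–3,5-dimethylpyrazole complex should convert the only doubly allylic CH2 group, between the methylidene-bearing carbon and the vinyl bromide, into the cross-conjugated ketone; the other allylic position is quaternary.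

Step 15
Reactants: 23 (6S,8S,9S)-2,8-dibromo-9-chloro-1,1,9-trimethyl-5-methylidenespiro[5.5]undec-2-en-4-one
Product: 24 (4R,6S,8S,9S)-2,8-dibromo-9-chloro-1,1,9-trimethyl-5-methylidenespiro[5.5]undec-2-en-4-ol
Conditions: (S)-2-methyl-CBS-oxazaborolidine (0.5 equiv), catecholborane, toluene, −78 °C; then MeOH, aq NaHCO3
Reagents that add atoms: none
Why: Corey–Bakshi–Shibata reduction delivers hydride 1,2 under reagent control; the fully substituted methylidene-bearing α-carbon acts as the large group and the CH= carbon as the small one, so the (S)-catalyst should give the (4R)-alcohol.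

**Compound list**

1 | 4-methoxy-3-methylphenol | COc1ccc(O)cc1C | starting material
2 | 4,4-dimethoxy-3-methylcyclohexa-2,5-dien-1-one | COC1(OC)C=CC(=O)C=C1C | intermediate
3 | 4,4-dimethoxy-3-methylcyclohex-2-en-1-one | COC1(OC)CCC(=O)C=C1C | intermediate
4 | [(4,4-dimethoxy-3,3-dimethylcyclohex-1-en-1-yl)oxy]trimethylsilane | COC1(OC)CCC(O[Si](C)(C)C)=CC1(C)C | intermediate
5 | 2-[(dimethylamino)methyl]-4,4-dimethoxy-3,3-dimethylcyclohexan-1-one (racemic) | CN(C)CC1C(=O)CCC(OC)(OC)C1(C)C | intermediate
6 | [(3,3-dimethoxy-2,2-dimethyl-6-oxocyclohexyl)methyl]trimethylammonium iodide | C[N+](C)(C)CC1C(=O)CCC(OC)(OC)C1(C)C.[I-] | intermediate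
7 | 4,4-dimethoxy-3,3-dimethyl-2-methylidenecyclohexan-1-one | C=C1C(=O)CCC(OC)(OC)C1(C)C | intermediate
8 | 1-methoxy-1-(trimethylsilyloxy)ethene | C=C(OC)O[Si](C)(C)C | starting material
9 | methyl 3-[5,5-dimethoxy-6,6-dimethyl-2-(trimethylsilyloxy)cyclohex-1-en-1-yl]propanoate | COC(=O)CCC1=C(O[Si](C)(C)C)CCC(OC)(OC)C1(C)C | intermediate
10 | methyl acrylate | C=CC(=O)OC | starting material
11 | potassium 4,4-dimethoxy-2-(3-methoxy-3-oxopropyl)-3,3-dimethylcyclohex-1-en-1-olate | COC(=O)CCC1=C([O-])CCC(OC)(OC)C1(C)C.[K+] | intermediate
12 | potassium ester enolate of dimethyl 3,3'-(4,4-dimethoxy-3,3-dimethyl-2-oxocyclohexane-1,1-diyl)dipropanoate | COC(=O)CCC1(CC=C([O-])OC)C(=O)CCC(OC)(OC)C1(C)C.[K+] | intermediate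
13 | methyl 10,10-dimethoxy-11,11-dimethyl-3,7-dioxospiro[5.5]undecane-2-carboxylate (racemic) | O=C1CCC(OC)(OC)C(C)(C)C12CC(C(=O)OC)C(=O)CC2 | intermediate
14 | methyl 10,10-dimethoxy-11,11-dimethyl-7-methylidene-3-oxospiro[5.5]undecane-2-carboxylate (racemic) | C=C1CCC(OC)(OC)C(C)(C)C12CC(C(=O)OC)C(=O)CC2 | intermediate
15 | 10,10-dimethoxy-11,11-dimethyl-7-methylidenespiro[5.5]undecan-3-one | C=C1CCC(OC)(OC)C(C)(C)C12CCC(=O)CC2 | intermediate
16 | {[(6S)-10,10-dimethoxy-11,11-dimethyl-7-methylidenespiro[5.5]undec-2-en-3-yl]oxy}trimethylsilane | C=C1CCC(OC)(OC)C(C)(C)[C@]12CCC(O[Si](C)(C)C)=CC2 | intermediate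
17 | (2R,6S)-2-bromo-10,10-dimethoxy-11,11-dimethyl-7-methylidenespiro[5.5]undecan-3-one | C=C1CCC(OC)(OC)C(C)(C)[C@]12CCC(=O)[C@H](Br)C2 | intermediate
18 | (2S,6S)-2-bromo-10,10-dimethoxy-11,11-dimethyl-7-methylidenespiro[5.5]undecan-3-one | C=C1CCC(OC)(OC)C(C)(C)[C@]12CCC(=O)[C@@H](Br)C2 | intermediate
19 | (2S,6S)-2-bromo-10,10-dimethoxy-3,11,11-trimethyl-7-methylidenespiro[5.5]undecan-3-ol (both C3 epimers) | C=C1CCC(OC)(OC)C(C)(C)[C@]12CCC(C)(O)[C@@H](Br)C2 | intermediate
20 | (2S,3S,6S)-2-bromo-3-chloro-10,10-dimethoxy-3,11,11-trimethyl-7-methylidenespiro[5.5]undecane | C=C1CCC(OC)(OC)C(C)(C)[C@]12CC[C@](C)(Cl)[C@@H](Br)C2 | intermediate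
21 | (6S,8S,9S)-8-bromo-9-chloro-1,1,9-trimethyl-5-methylidenespiro[5.5]undecan-2-one | C=C1CCC(=O)C(C)(C)[C@]12CC[C@](C)(Cl)[C@@H](Br)C2 | intermediate
22 | (6S,8S,9S)-2,8-dibromo-9-chloro-1,1,9-trimethyl-5-methylidenespiro[5.5]undec-2-ene | C=C1CC=C(Br)C(C)(C)[C@]12CC[C@](C)(Cl)[C@@H](Br)C2 | intermediate
23 | (6S,8S,9S)-2,8-dibromo-9-chloro-1,1,9-trimethyl-5-methylidenespiro[5.5]undec-2-en-4-one | C=C1C(=O)C=C(Br)C(C)(C)[C@]12CC[C@](C)(Cl)[C@@H](Br)C2 | intermediate
24 | (4R,6S,8S,9S)-2,8-dibromo-9-chloro-1,1,9-trimethyl-5-methylidenespiro[5.5]undec-2-en-4-ol | C=C1[C@H](O)C=C(Br)C(C)(C)[C@]12CC[C@](C)(Cl)[C@@H](Br)C2 | target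

**Count and risks**

Total step count: 15. Longest linear sequence: 15 steps (from 1).

Steps most likely to fail:

Step 6 (key step). The tetrasubstituted enolate, flanked by the CMe2 carbon, may add too slowly to the acrylate, so that proton transfer to the other α-position or acrylate oligomerisation takes over. Fallback: from 7, a Diels–Alder reaction with 2-(trimethylsilyloxy)buta-1,3-diene (toluene, 110 °C) should give, with para orientation, the racemic spiro enol silane ketone F1. Wittig methylenation (Ph3P=CH2) of its ring A ketone gives the racemic enol silane F2, and K2CO3 in MeOH frees ketone 15, where the route is rejoined.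

Step 3. Conjugate addition at the β-carbon next to the ketal carbon may be slow, with competing 1,2-addition or reductive loss of methoxide. Fallback: from 3, Luche reduction (NaBH4, CeCl3) gives the allylic alcohol F3. Hydroxyl-directed Simmons–Smith cyclopropanation (Et2Zn, CH2I2) gives the cyclopropyl carbinol F4, and Swern oxidation gives the cyclopropyl ketone F5. Dissolving-metal opening of the exocyclic cyclopropane bond (Li, NH3) makes the gem-dimethyl group together with the same regiodefined enolate, which Me3SiCl traps as silyl enol ether 4, where the route is rejoined.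

Step 9. The two enantiotopic α-methylene groups may be discriminated incompletely, so that low enantiomeric purity is carried through the route. Fallback: from 15, organocatalytic enamine α-bromination (C2-symmetric 4,5-diphenylimidazolidine, PhCO2H, 4,4-dibromo-2,6-di-tert-butylcyclohexa-2,5-dienone) would give the α-bromo ketone directly. LiBr equilibration as in step 10 then leads to 18, where the route is rejoined; no new compound is passed.

Further compounds
F1 | step 6 | 10,10-dimethoxy-11,11-dimethyl-3-(trimethylsilyloxy)spiro[5.5]undec-2-en-7-one (racemic) | O=C1CCC(OC)(OC)C(C)(C)C12CCC(O[Si](C)(C)C)=CC2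
F2 | step 6 | [(10,10-dimethoxy-11,11-dimethyl-7-methylidenespiro[5.5]undec-2-en-3-yl)oxy]trimethylsilane (racemic) | C=C1CCC(OC)(OC)C(C)(C)C12CCC(O[Si](C)(C)C)=CC2
F3 | step 3 | 4,4-dimethoxy-3-methylcyclohex-2-en-1-ol | COC1(OC)CCC(O)C=C1C
F4 | step 3 | 5,5-dimethoxy-6-methylbicyclo[4.1.0]heptan-2-ol | COC1(OC)CCC(O)C2CC12C
F5 | step 3 | 5,5-dimethoxy-6-methylbicyclo[4.1.0]heptan-2-one | COC1(OC)CCC(=O)C2CC12C
F0 | step 9 | none | none
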